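The data are calculated from invented constants, and the scatter is random.

In the early minutes of the closed flasks, J is just appearing, while free G falls at a pace that follows the Q charged. The red run, over 40.0 min, gives 0.400 min⁻¹ for G lost per minute per Q charged, the turnover rate. That is one G per Q every 2.50 min on average. The amber run, with twice the Q, reads 0.392 min⁻¹, and the violet run, with half the Q, reads 0.448 min⁻¹.

all flasks: L 0.0544 M
- red: G 0.068 M; Q 1.7 mM; run made earlier
- violet: G 0.068 M; Q 0.85 mM; run made earlier
- amber: G 0.068 M; Q 3.4 mM; run made earlier
- eta: G 0.068 M; Q 1.7 mM; a single well-mixed tank run continuously and read at steady state, 200 min in it on average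
- epsilon: G 0.068 M; Q 1.7 mM; one stirred flow tank at steady state, fed with the mixture as stated, mean residence time 40 min
- alpha: G 0.068 M; Q 1.7 mM; everything together in a closed stirred flask, run for 40 min; time 40 min
- gamma: G 0.068 M (fed, over 40.0 min); Q 1.7 mM; a stirred flask in which G is dosed at a steady rate over 40.0 min without added volume, worked up at 40 min; time 40 min

- red (time / min: J / %, G / %): 10.0: 9, 86; 20.0: 11, 76; 30.0: 19, 68; 40.0: 22, 60
- violet (time / min: J / %, G / %): 6.00: 3, 95; 12.0: 8, 91; 20.0: 9, 86; 25.0: 7, 86
- amber (time / min: J / %, G / %): 6.00: 10, 82; 12.0: 18, 71; 20.0: 25, 56; 25.0: 35, 51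

(readings scatter by 2 percentage points)

- the stated concentrations are those of everything mixed, before any reaction; amounts are the same in each set-up
- the feed brings no volume worth counting
- the earlier runs were made in a closed, stirred flask
- a reading or a percentage of J counts all its forms, free or not
- a reading of G is of its free form alone

1. the set-up with the highest amount of J at the outlet or at the end, in percent of the G put in ("none" if the first two lie within 2 percentage points) (eta / epsilon / alpha / gamma / none)
2. amount of J at the outlet or at the end, in percent of the G put in, eta
3. amount of J at the outlet or at the end, in percent of the G put in, epsilon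
4. amount of J at the outlet or at the end, in percent of the G put in, alpha
5. amount of J at the outlet or at the end, in percent of the G put in, gamma

At 40.0 min, a closed flask like the red run will show 60 % of G free and 22 % of J, so J is 55.0 % of the G lost. Keep Q as charged, since the pace goes with it.

Red, violet and amber start at the same 0.068 M of G, so they show no order in c(G). At 6.00 min, the gap between G lost and J reads 8 percentage points in amber and 2 points in violet. Amber's Q, taking up G one to one, holds at most 5.00 % of the G charged, so the amber gap, read larger than that, is not Q occupied alone. This reckoning assumes a saturated catalyst, zero order in c(G), without support from these gaps. Dosing over 40.0 min then keeps the pace, which loses 40.0 % of the charge and gives 22.0 % of J in gamma.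

The forecast differs there. It names eta best, with 36 % in eta, 20 % in epsilon, 23 % in alpha and 15 % in gamma, reasoning that “dosed G has less average time to react”.

The flasks give 34.8 % in eta, 18.1 % in epsilon, 23.5 % in alpha and 22.7 % in gamma, so eta stands first.

    G + Q → D (k = 140 L mol⁻¹ min⁻¹)
    L + D ⇌ E (K = 8.50 L mol⁻¹, k = 19.0 L mol⁻¹ min⁻¹)
    E → Q + J (k = 1.90 min⁻¹)
    G + J ⇌ X, settled at all times (K = 5.50 L mol⁻¹)
    G + J → Z (k = 0.320 L mol⁻¹ min⁻¹)

Gamma lies 7.7 points above the forecast. It ended with 63.1 % of its G free, which is a turnover rate of 0.369 min⁻¹ against 0.400 min⁻¹ in the red run. Epsilon, with 60.6 % of its G free at the outlet after 40 min in the tank on average, gives a turnover rate of 0.394 min⁻¹.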